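Readings and results were generated by integration with constants of no real substance, noise included.

**Balance.** Nothing leaves a closed flask, so E, Q and whatever goes unseen add up to the charge. In the ochre run, the very flask asked about, the last reading leaves 23.0% unseen.

| flask | E | D | remark | time |
|---|---|---|---|---|
| ochre | 0.48 M | 9.6 mM | the very flask that is asked about, followed so far |  |
| amber | 0.96 M | 9.6 mM | run made earlier |  |
| flask | 0.48 M | 9.6 mM |  | 12 h |

| run | time / min | Q / % | E / % |
|---|---|---|---|
| ochre | 60.0 | 25 | 58 |
| ochre | 180 | 30 | 47 |
| ochre | 360 | 26 | 50 |
| ochre | 480 | 25 | 49 |
| ochre | 720 | 29 | 48 |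
| amber | 1.33 | 0 | 96 |
| amber | 4.00 | 9 | 93 |
| amber | 8.00 | 10 | 92 |
| amber | 12.0 | 13 | 85 |
| amber | 15.0 | 14 | 79 |

(readings scatter by 2 percentage points)
- larch: at 12 h add D, 100% of the amount charged, then wait 12 h
- birch: at 12 h take out 90% of the Q then present, then wait 12 h
- oak: at 12 h add E, 50.0% of the amount charged, then wait 12 h
- maple: change nothing and wait 12 h more
- Q that was removed still counts
- additions bring no volume worth counting
- Q, in percent of the E first charged, at 12 h
- which option adds most Q ("none" when 2 percentage points or less is all one gets) (larch / birch / oak / maple / none)
- Q present, with what was taken out counted in, in percent of the E first charged, after oak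
- Q present, with what was taken out counted in, in percent of the E first charged, after maple

**Rest share.** From 180 min on, the ochre readings stand still within the scatter, with E near 48.5% and Q near 27.5%. That second figure is the rest share: the part of the material in the flask that stands as Q once it rests.

**Live D.** Suppose D lasts, so that the rest is a balance (thermodynamic control). The last amber reading gives E a first-order constant of 0.0157 min⁻¹. Scaled by the distance to rest, the approach has a half-life of 22.7 min, so the time asked holds 31.7 half-lives. This curve puts E at 56.8% at 60.0 min, and ochre reads 58%.

**Dead D.** Suppose instead that D dies early. The rest is then a stop, fresh D restarts the flask, and the other options do nothing. This version needs a decay constant of its own, and the live curve needs none.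

**Own reckoning.** A partly fading D lies between the two, and the ochre reading at 60.0 min does not choose between them. This reckoning commits to the live end as the version without a decay constant, which is a choice and no proof. Then Q stands at the rest share now and after maple, and larch gains nothing. Oak gives 41.2%, a gain of 14 percentage points. Birch gains 18 points, so birch beats oak.

**Forecast.** The forecast differs, giving 27% now, 27.5% after oak and 27% after maple, and naming larch, since “the catalyst has died”.

**Flask result.** The flask gives 27.3%, 27.3% after maple and 40.9% after oak. Best is birch with 18 points, then oak with 14 points, and larch adds 0 points. After oak, Q is 27.3% of the material, against the rest share of 27.5%.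

    E + D ⇌ Q + D, rate k1*[E]*[D] forward; the back reaction follows from the equilibrium constant (K = 0.600, k = 0.0390 L mol⁻¹ s⁻¹)
    Q + D ⇌ L + D, rate k2*[D]*[Q] forward; the back reaction follows from the equilibrium constant (K = 0.997, k = 0.0230 L mol⁻¹ s⁻¹)
    L + D ⇌ E + D, rate k3*[D]*[L] forward; the back reaction follows from the equilibrium constant (k = 0.00904 L mol⁻¹ s⁻¹)
    2 D ⇌ G, settled at all times (K = 38.0 L mol⁻¹)

**More D.** The neighbouring flask is charged with 0.038 M of D. There 44.0% of the catalyst stands as D and 56.0% as G, so free D is 2.60 times that of the asked flask. The count rises to 82.3 half-lives, and the rest share still says 27.5%. That neighbour holds Q at 27.3%.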